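C1 is the CH2 on the six-membered carbocycle, C2=C3 and C6=C7 are the E alkenes, C10 bears OAc, C11 bears OH and CH3, and C14=C15 is the terminal alkene.
Retrosynthetic cuts, in order: quinone to hydroquinone dimethyl ether, acetate off, C14=C15 (Wittig on a lactol), C11–CH3 (methyl addition to a ring ketone), pyranone back to furan, C8–C9 (enolate allylation), aryl–C1 (aryl-metal allylation).
Enabling feature: C10 (secondary C–O), C11 (tertiary C–O), C12, C13 and C14 (alkene CH) match a 2-furyl carbinol, with C10 the carbinol carbon and C11–C14 the furan carbons C2–C5. Oxidative ring expansion converts this into the six-membered ring O–C10–C11–C12–C13–C14, with the C10 oxygen in the ring, a ketone at C11 and a lactol at C14.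
Forward order: arene plus geranyl unit, functionalisation at C8, union with 2-acetylfuran, ketone reduction, furan-to-pyranone expansion, methyl addition, saturation of the ring alkene, ring opening by olefination, acetylation, quinone release. The pyran is the only ring built, and it is opened again.
Stereochemistry: C10 (R) comes from catalyst-controlled asymmetric transfer hydrogenation. C11 (S) comes from substrate control in the trans pyranone acetal, where methyl enters anti to the axial anomeric methoxy group. C2=C3 (E) is bought with geranyl bromide and C6=C7 (E) comes from E-selective allylic oxidation.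
Key step: step 6

Notation: R = (3E,7E)-9-(2,5-dimethoxy-4-methylphenyl)-3,7-dimethylnona-3,7-dien-1-yl, that is C9 to C1 plus the arene.
Assumption: the configuration is read from the SMILES string as (10R,11S); compounds 1, 2, 7 and 18 are taken as catalogue chemicals.

Step 1
Reactants: 1 1-bromo-2,5-dimethoxy-4-methylbenzene; 2 geranyl bromide [(2E)-1-bromo-3,7-dimethylocta-2,6-diene]
Product: 4 1-[(2E)-3,7-dimethylocta-2,6-dien-1-yl]-2,5-dimethoxy-4-methylbenzene, via aryllithium 3 (not isolated)
Conditions: n-BuLi, THF, −78 °C; CuBr·SMe2 (10 mol %), then 2, −78 → 0 °C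
Reagents that add atoms: none
Why: Bromine–lithium exchange followed by copper-catalysed allylic substitution; the aryl-copper species should displace the primary allylic bromide at its CH2 carbon without allylic shift, so the E geometry of C2=C3 is kept.

Step 2
Reactants: 4 1-[(2E)-3,7-dimethylocta-2,6-dien-1-yl]-2,5-dimethoxy-4-methylbenzene
Product: 5 (2E,6E)-8-(2,5-dimethoxy-4-methylphenyl)-2,6-dimethylocta-2,6-dien-1-ol
Conditions: SeO2 (cat.), t-BuOOH, salicylic acid (cat.), CH2Cl2, 0 °C → rt, stopped short of full conversion
Reagents that add atoms: tert-butyl hydroperoxide, CC(C)(C)OO (oxygen source, relayed by the catalyst selenium dioxide, O=[Se]=O)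
Why: Riley-type allylic hydroxylation in its catalytic form; the ene reaction and [2,3]-shift should select the E methyl group of the terminal, least hindered trisubstituted alkene, which fixes C6=C7 as E, and limited conversion holds back attack on C2=C3 and over-oxidation.

Step 3
Reactants: 5 (2E,6E)-8-(2,5-dimethoxy-4-methylphenyl)-2,6-dimethylocta-2,6-dien-1-ol
Product: 6 1-[(2E,6E)-8-bromo-3,7-dimethylocta-2,6-dien-1-yl]-2,5-dimethoxy-4-methylbenzene
Conditions: CBr4, PPh3, CH2Cl2, −20 → 0 °C; used without storage
Reagents that add atoms: carbon tetrabromide, BrC(Br)(Br)Br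
Why: Appel reaction; the neutral SN2 displacement of the alkoxyphosphonium ion at the primary allylic carbon should proceed without transposition or E/Z scrambling and should leave the arene alone.

Step 4
Reactants: 7 2-acetylfuran; 6 1-[(2E,6E)-8-bromo-3,7-dimethylocta-2,6-dien-1-yl]-2,5-dimethoxy-4-methylbenzene
Product: 9 (4E,8E)-10-(2,5-dimethoxy-4-methylphenyl)-1-(furan-2-yl)-4,8-dimethyldeca-4,8-dien-1-one, via lithium enolate 8 (not isolated)
Conditions: 7 (2 equiv), LDA (commercial solution, 2 equiv), THF, −78 °C; then 6 (1 equiv), DMPU, −78 → −20 °C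
Reagents that add atoms: none
Why: SN2 alkylation of a kinetic lithium enolate forms C8–C9; 7 can enolise only toward its methyl group, the primary allylic bromide reacts cold at its CH2 end, and an excess of the cheap enolate over 6 holds back a second alkylation.

Step 5
Reactants: 9 (4E,8E)-10-(2,5-dimethoxy-4-methylphenyl)-1-(furan-2-yl)-4,8-dimethyldeca-4,8-dien-1-one
Product: 10 (1R,4E,8E)-10-(2,5-dimethoxy-4-methylphenyl)-1-(furan-2-yl)-4,8-dimethyldeca-4,8-dien-1-ol
Conditions: RuCl[(R,R)-TsDPEN](p-cymene) (1 mol %), HCO2H–Et3N (5:2), CH2Cl2, rt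
Reagents that add atoms: none
Why: Noyori asymmetric transfer hydrogenation; the furan takes the aryl role in the six-membered Ru–H/N–H transition state (CH/π contact with the η6-arene), so the (R,R)-catalyst should give the (R)-carbinol at C10 as it does with aryl alkyl ketones, and isolated alkenes are not touched by this outer-sphere hydride transfer.

Step 6
Reactants: 10 (1R,4E,8E)-10-(2,5-dimethoxy-4-methylphenyl)-1-(furan-2-yl)-4,8-dimethyldeca-4,8-dien-1-ol
Product: 13 (2R)-6-hydroxy-2-R-2H-pyran-3(6H)-one as an anomeric mixture, via bromo hemiketal 11 (not isolated), via Z-enedione 12 (not isolated)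
Conditions: NBS (1.0 equiv, in portions), NaHCO3 (2 equiv), THF–H2O (4:1), 0 °C, dark
Reagents that add atoms: water, O
Why: Achmatowicz rearrangement: Br+ from NBS attacks the unsubstituted furan α-carbon C14, water traps the C11 oxocarbenium ion to give bromo hemiketal 11, and loss of HBr opens it to the Z-enedione 12 (ketone at C11, aldehyde at C14). The C10 hydroxyl then adds to the C14 aldehyde in a reversible 6-exo-trig hemiacetalisation that forms the O10–C14 bond and closes the ring O–C10–C11–C12–C13–C14, the Z geometry inherited from the furan keeping both ends within reach. No bond at C10 is touched, so the configuration and enantiopurity from step 5 pass into the ring, while the only new stereocentre, anomeric C14, is under thermodynamic (anomeric-effect) control, is expected as a mixture and is sorted out in step 7. The oxidant must choose the furan over two trisubstituted alkenes and a dialkyl-dimethoxyarene; the 2-alkylfuran is the most nucleophilic π system of 10, and slow addition of exactly one equivalent of NBS at 0 °C in bicarbonate-buffered medium (no HBr build-up, no surplus Br+) exploits that rate gap.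

Step 7
Reactants: 13 (2R)-6-hydroxy-2-R-2H-pyran-3(6H)-one
Product: 14 (2R,6S)-6-methoxy-2-R-2H-pyran-3(6H)-one (trans acetal)
Conditions: HC(OMe)3, BF3·OEt2 (cat.), Et2O, 0 °C; cis acetal removed by chromatography
Reagents that add atoms: trimethyl orthoformate, COC(OC)OC
Why: Acid-catalysed acetalisation of the lactol through the ring oxocarbenium ion (Fischer-glycosidation type); the exchange is reversible, so the anomeric effect should favour the acetal with axial methoxy and equatorial side chain (trans, 6S), while the orthoformate takes up the water.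

Step 8
Reactants: 14 (2R,6S)-6-methoxy-2-R-2H-pyran-3(6H)-one
Product: 15 (2R,3S,6S)-6-methoxy-3-methyl-2-R-3,6-dihydro-2H-pyran-3-ol
Conditions: anhydrous CeCl3, MeLi, THF, −78 °C; then 14, −78 °C; aq. NaHCO3 quench
Reagents that add atoms: methyllithium, [Li]C (delivered as methylcerium dichloride)
Why: Organocerium 1,2-addition; the weakly basic, oxophilic reagent should add to the carbonyl without enolising C10 or adding 1,4, and in the half-chair of 14 (side chain pseudo-equatorial, methoxy pseudo-axial) it should approach C11 axially from the face opposite the methoxy group and the axial C10–H, where the 1,3-positions (ring O and sp2 C13) carry no axial substituent, so methyl ends up cis to the C10 side chain and hydroxyl trans to it, which is 11S.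

Step 9
Reactants: 15 (2R,3S,6S)-6-methoxy-3-methyl-2-R-3,6-dihydro-2H-pyran-3-ol
Product: 16 (2R,3S,6S)-6-methoxy-3-methyl-2-R-oxan-3-ol
Conditions: 2-nitrobenzenesulfonohydrazide (in portions), Et3N, CH2Cl2, rt, stopped when 15 is consumed
Reagents that add atoms: none
Why: Diimide reduction, well established for 2,3-unsaturated pyranosides; the rate of the concerted syn hydrogen transfer falls with alkene substitution, so the cis-disubstituted ring alkene C12=C13 should react ahead of the two trisubstituted chain alkenes, and the neutral medium should not ionise the allylic acetal or the tertiary allylic alcohol.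

Step 10
Reactants: 16 (2R,3S,6S)-6-methoxy-3-methyl-2-R-oxan-3-ol
Product: 17 (5S,6R)-5-methyl-6-R-oxane-2,5-diol (lactol, anomeric mixture)
Conditions: 1 M aq. HCl, THF, rt
Reagents that add atoms: water, O
Why: Acetal hydrolysis; with no electronegative group on C12 or C13 the oxocarbenium ion forms easily, so dilute acid at room temperature should suffice and spare the trisubstituted alkenes, the aryl ethers and the now non-allylic tertiary alcohol, and all ring–chain tautomers of 17 react through the same aldehyde in step 11.

Step 11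
Reactants: 17 (5S,6R)-5-methyl-6-R-oxane-2,5-diol; 18 isopropyltriphenylphosphonium iodide
Product: 21 (6S,7R,10E,14E)-16-(2,5-dimethoxy-4-methylphenyl)-2,6,10,14-tetramethylhexadeca-2,10,14-triene-6,7-diol [the (10R,11S)-diol], via isopropylidene ylide 19 (not isolated), via open hydroxy aldehyde 20 (not isolated)
Conditions: 18 (4 equiv), n-BuLi (4 equiv), THF, 0 °C; then 17, 0 °C → rt
Reagents that add atoms: none
Why: Wittig olefination of a lactol through its open hydroxy aldehyde tautomer; the first equivalents of ylide deprotonate the two hydroxyl groups, the remainder olefinates C14 and thereby frees the C10 hydroxyl, and the symmetric isopropylidene terminus raises no E/Z question.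

Step 12
Reactants: 21 the (10R,11S)-diol
Product: 22 (6S,7R,10E,14E)-16-(2,5-dimethoxy-4-methylphenyl)-6-hydroxy-2,6,10,14-tetramethylhexadeca-2,10,14-trien-7-yl acetate
Conditions: Ac2O (1.5 equiv), pyridine, DMAP (cat.), CH2Cl2, 0 °C → rt
Reagents that add atoms: acetic anhydride, CC(=O)OC(C)=O
Why: DMAP-catalysed acylation; the secondary C10 hydroxyl should react while the hindered tertiary C11 hydroxyl stays free under these mild conditions, and the ester also removes the free 1,2-diol before the oxidant of the last step is applied.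

Step 13
Reactants: 22 the C10 acetate with the dimethoxyarene
Product: 23 Chabrolobenzoquinone H
Conditions: (NH4)2Ce(NO3)6 (2.5 equiv), MeCN–H2O (3:1), 0 °C, short reaction time
Reagents that add atoms: water, O
Why: Oxidative demethylation of a 1,4-dimethoxyarene with ceric ammonium nitrate; two one-electron oxidations with attack of water at the methoxy-bearing ring carbons release two methanol and the quinone, and the electron-rich arene should be oxidised far faster than the isolated alkenes, the acetate or the tertiary alcohol.

Compound list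
1 | 1-bromo-2,5-dimethoxy-4-methylbenzene | COc1cc(Br)c(OC)cc1C | starting material
2 | geranyl bromide | CC(C)=CCC/C(C)=C/CBr | starting material
3 | (2,5-dimethoxy-4-methylphenyl)lithium, formed in the flask | [Li]c1cc(OC)c(C)cc1OC | intermediate
4 | 1-[(2E)-3,7-dimethylocta-2,6-dien-1-yl]-2,5-dimethoxy-4-methylbenzene | CC(C)=CCC/C(C)=C/Cc1cc(OC)c(C)cc1OC | intermediate
5 | (2E,6E)-8-(2,5-dimethoxy-4-methylphenyl)-2,6-dimethylocta-2,6-dien-1-ol | OC/C(C)=C/CC/C(C)=C/Cc1cc(OC)c(C)cc1OC | intermediate
6 | 1-[(2E,6E)-8-bromo-3,7-dimethylocta-2,6-dien-1-yl]-2,5-dimethoxy-4-methylbenzene | BrC/C(C)=C/CC/C(C)=C/Cc1cc(OC)c(C)cc1OC | intermediate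
7 | 2-acetylfuran | CC(=O)c1ccco1 | starting material
8 | lithium 1-(furan-2-yl)ethen-1-olate, formed in the flask | [Li]OC(=C)c1ccco1 | intermediate
9 | (4E,8E)-10-(2,5-dimethoxy-4-methylphenyl)-1-(furan-2-yl)-4,8-dimethyldeca-4,8-dien-1-one | O=C(CC/C(C)=C/CC/C(C)=C/Cc1cc(OC)c(C)cc1OC)c1ccco1 | intermediate
10 | (1R,4E,8E)-10-(2,5-dimethoxy-4-methylphenyl)-1-(furan-2-yl)-4,8-dimethyldeca-4,8-dien-1-ol | O[C@H](CC/C(C)=C/CC/C(C)=C/Cc1cc(OC)c(C)cc1OC)c1ccco1 | intermediate
11 | (1R,4E,8E)-1-(5-bromo-2-hydroxy-2,5-dihydrofuran-2-yl)-10-(2,5-dimethoxy-4-methylphenyl)-4,8-dimethyldeca-4,8-dien-1-ol, ring diastereomers, formed in the flask | O[C@H](CC/C(C)=C/CC/C(C)=C/Cc1cc(OC)c(C)cc1OC)C1(O)C=CC(Br)O1 | intermediate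
12 | (2Z,5R,8E,12E)-14-(2,5-dimethoxy-4-methylphenyl)-5-hydroxy-8,12-dimethyl-4-oxotetradeca-2,8,12-trienal, formed in the flask | O[C@H](CC/C(C)=C/CC/C(C)=C/Cc1cc(OC)c(C)cc1OC)C(=O)/C=C\C=O | intermediate
13 | (2R)-6-hydroxy-2-R-2H-pyran-3(6H)-one, anomeric mixture | O=C1C=CC(O)O[C@@H]1CC/C(C)=C/CC/C(C)=C/Cc1cc(OC)c(C)cc1OC | intermediate
14 | (2R,6S)-6-methoxy-2-R-2H-pyran-3(6H)-one, trans | CO[C@@H]1C=CC(=O)[C@@H](CC/C(C)=C/CC/C(C)=C/Cc2cc(OC)c(C)cc2OC)O1 | intermediate
15 | (2R,3S,6S)-6-methoxy-3-methyl-2-R-3,6-dihydro-2H-pyran-3-ol | CO[C@@H]1C=C[C@](C)(O)[C@@H](CC/C(C)=C/CC/C(C)=C/Cc2cc(OC)c(C)cc2OC)O1 | intermediate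
16 | (2R,3S,6S)-6-methoxy-3-methyl-2-R-oxan-3-ol | CO[C@@H]1CC[C@](C)(O)[C@@H](CC/C(C)=C/CC/C(C)=C/Cc2cc(OC)c(C)cc2OC)O1 | intermediate
17 | (5S,6R)-5-methyl-6-R-oxane-2,5-diol, anomeric mixture | OC1CC[C@](C)(O)[C@@H](CC/C(C)=C/CC/C(C)=C/Cc2cc(OC)c(C)cc2OC)O1 | intermediate
18 | isopropyltriphenylphosphonium iodide | CC(C)[P+](c1ccccc1)(c1ccccc1)c1ccccc1.[I-] | starting material
19 | isopropylidenetriphenylphosphorane, formed in the flask | CC(C)=P(c1ccccc1)(c1ccccc1)c1ccccc1 | intermediate
20 | (4S,5R,8E,12E)-14-(2,5-dimethoxy-4-methylphenyl)-4,5-dihydroxy-4,8,12-trimethyltetradeca-8,12-dienal, open tautomer of 17 in the flask | O[C@H](CC/C(C)=C/CC/C(C)=C/Cc1cc(OC)c(C)cc1OC)[C@@](C)(O)CCC=O | intermediate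
21 | (6S,7R,10E,14E)-16-(2,5-dimethoxy-4-methylphenyl)-2,6,10,14-tetramethylhexadeca-2,10,14-triene-6,7-diol | O[C@H](CC/C(C)=C/CC/C(C)=C/Cc1cc(OC)c(C)cc1OC)[C@@](C)(O)CCC=C(C)C | intermediate
22 | (6S,7R,10E,14E)-16-(2,5-dimethoxy-4-methylphenyl)-6-hydroxy-2,6,10,14-tetramethylhexadeca-2,10,14-trien-7-yl acetate | CC(=O)O[C@H](CC/C(C)=C/CC/C(C)=C/Cc1cc(OC)c(C)cc1OC)[C@@](C)(O)CCC=C(C)C | intermediate
23 | Chabrolobenzoquinone H, (10R,11S) | CC(=O)O[C@H](CC/C(C)=C/CC/C(C)=C/CC1=CC(=O)C(C)=CC1=O)[C@@](C)(O)CCC=C(C)C | target

Total step count: 13 steps.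
Longest linear sequence: 13 steps (from 1 to 23); 2, 7 and 18 enter as bought compounds.

Steps most likely to fail

1. Step 6 (key step).
- What may go wrong: the bromonium source is shared between the furan, the chain alkenes (bromohydrin formation) and the arene (ring bromination), so conversion and purity both suffer.
- Fallback, from 10 back to 13: the electrophilic halogen is replaced by a cycloaddition. Dye-sensitised photooxygenation (O2, methylene blue, visible light, CH2Cl2, −78 °C) should add singlet oxygen across C11 and C14 of the furan, the fastest singlet-oxygen acceptor in the molecule, to give the 2,5-endoperoxide F1.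
- Dimethyl sulfide added cold then cleaves the O–O bond reductively to the Z-enedione 12, which closes to 13 as in the main route. The same bonds form and the same ring closes.

2. Step 8.
- What may go wrong: poor facial selectivity of the methyl transfer if the small anomeric methoxy group shields its face too weakly, or partial enolisation at C10.
- Fallback, from 13 back to 17: the control element is enlarged and the later unmasking is changed from acid to fluoride. Silylation of lactol 13 (TBSCl, imidazole, CH2Cl2) should give the trans silyl acetal, (2R,6R)-6-(tert-butyldimethylsilyloxy)-2-R-2H-pyran-3(6H)-one F2.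
- Its bulky axial silyloxy group blocks one face more effectively, so methylcerium addition should give the tertiary allylic alcohol F3, diimide reduction the saturated silyl acetal F4, and buffered TBAF the lactol 17 without any acid step.

3. Step 9.
- What may go wrong: over-reduction, that is, hydrogen transfer to the trisubstituted chain alkenes before the hindered ring alkene (next to the quaternary C11) is consumed.
- Fallback, from 14 back to 16: the ring alkene is removed while it is still electronically distinct as an enone. Copper hydride conjugate reduction (Stryker's reagent, toluene, rt), which does not touch isolated alkenes, should give the saturated ketone (2R,6S)-6-methoxy-2-R-oxan-3-one F5.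
- The ketone is precomplexed with methylaluminium bis(2,6-di-tert-butyl-4-methylphenoxide), which occupies the equatorial side of the carbonyl. Addition of MeLi (toluene, −78 °C) should then force axial delivery of methyl, giving axial methyl and equatorial hydroxyl, which is the C11 configuration of 16.

Further compounds
F1 | step 6 | (1R,4E,8E)-10-(2,5-dimethoxy-4-methylphenyl)-4,8-dimethyl-1-(2,3,7-trioxabicyclo[2.2.1]hept-5-en-1-yl)deca-4,8-dien-1-ol (furan endoperoxide, diastereomers at the bridgeheads) | O[C@H](CC/C(C)=C/CC/C(C)=C/Cc1cc(OC)c(C)cc1OC)C12C=CC(OO1)O2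
F2 | step 8 | (2R,6R)-6-(tert-butyldimethylsilyloxy)-2-R-2H-pyran-3(6H)-one, trans | CC(C)(C)[Si](C)(C)O[C@@H]1C=CC(=O)[C@@H](CC/C(C)=C/CC/C(C)=C/Cc2cc(OC)c(C)cc2OC)O1
F3 | step 8 | (2R,3S,6R)-6-(tert-butyldimethylsilyloxy)-3-methyl-2-R-3,6-dihydro-2H-pyran-3-ol | CC(C)(C)[Si](C)(C)O[C@@H]1C=C[C@](C)(O)[C@@H](CC/C(C)=C/CC/C(C)=C/Cc2cc(OC)c(C)cc2OC)O1
F4 | step 8 | (2R,3S,6R)-6-(tert-butyldimethylsilyloxy)-3-methyl-2-R-oxan-3-ol | CC(C)(C)[Si](C)(C)O[C@@H]1CC[C@](C)(O)[C@@H](CC/C(C)=C/CC/C(C)=C/Cc2cc(OC)c(C)cc2OC)O1
F5 | step 9 | (2R,6S)-6-methoxy-2-R-oxan-3-one | CO[C@@H]1CCC(=O)[C@@H](CC/C(C)=C/CC/C(C)=C/Cc2cc(OC)c(C)cc2OC)O1
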